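**Strategy.** The route rests on making the methoxy-bearing benzo ring (C3a–C4–C5–C6–C7–C7a) and the fused γ-lactam of the isoindolinone in one operation from an open-chain diyne. C3a–C4 and C7a–C7 are each a pair of adjacent ring carbons joined through C3–N2–C1, so they can be the two alkynes of a 1,6-diyne, with C5–C6 supplied by acetylene. A rhodium(I) [2+2+2] cycloaddition then forms C3a–C7a, C4–C5 and C6–C7. The precursor 15 is the N-tosyl propiolamide of an (S)-1-aryl-3-methoxypropargylamine whose aryl group is a bis-benzylated methyl orsellinate. C3 is set beforehand by an alkynylalane addition to a sulfinimine. Deprotection, dearomatising gem-diprenylation and demethylative decarboxylation finish the synthesis.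

Key step: step 8

Assumption: the alkynylalane adds to sulfinimine 5 through the aluminium–sulfinyl-oxygen chelate (chair), as cyano- and alkoxyethynyl-alanes do with N-sulfinyl aldimines; the enantiomer of 4 is chosen so that the (1S) adduct is formed, and the diastereomers of 11 are separable.

Design notes:
- **Tosyl on nitrogen.** A secondary propiolamide prefers the transoid amide rotamer, which holds the two alkynes apart. The tosyl group populates the cisoid rotamer and is removed reductively once the arene exists.
- **No acid while the ynol ether is present.** A 1-alkoxyalkyne adds HX and carboxylic acids. The p-tolylsulfinyl auxiliary is therefore oxidised to the tosyl group, not cleaved, and propiolic acid is introduced as its preformed acid chloride.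
- **Benzyl ethers on the phenols.** They are released by neutral hydrogenolysis, which avoids acid at the ionisable diarylmethyl C3–N bond.

Step 1
Reactants: 1 methyl orsellinate
Product: 2 methyl 3-formyl-2,4-dihydroxy-6-methylbenzoate (methyl haematommate)
Conditions: Cl2CHOMe, TiCl4, CH2Cl2, 0 °C → rt; aq. HCl
Reagents that add atoms: dichloromethyl methyl ether ClC(Cl)OC; water O
Why: Rieche formylation, in which titanium-bound phenoxide directs the chloro(methoxy)methyl cation to C3, the ring carbon ortho to both hydroxyls (the position orsellinates also offer to Gattermann formylation and C-methylation), and aqueous hydrolysis releases the aldehyde; any 5-formyl isomer is removed by crystallisation.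

Step 2
Reactants: 2 methyl 3-formyl-2,4-dihydroxy-6-methylbenzoate
Product: 3 methyl 2,4-bis(benzyloxy)-3-formyl-6-methylbenzoate
Conditions: BnBr, K2CO3, DMF, 60 °C
Reagents that add atoms: benzyl bromide BrCc1ccccc1
Why: Williamson etherification of both chelated phenols; benzyl ethers should survive the organometallic, oxidative and rhodium steps and are later removed without acid or base.

Step 3
Reactants: 3 methyl 2,4-bis(benzyloxy)-3-formyl-6-methylbenzoate, 4 4-methylbenzenesulfinamide (enantiomer chosen for 1S in 11)
Product: 5 methyl 2,4-bis(benzyloxy)-6-methyl-3-{(E)-[(4-methylbenzenesulfinyl)imino]methyl}benzoate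
Conditions: Ti(OEt)4, THF, 60 °C
Reagents that add atoms: none
Why: Titanium(IV) ethoxide-mediated condensation (Lewis acid and water scavenger) should give the E-configured N-sulfinyl aldimine without touching sulfur, whose configuration is carried into 5.

Step 4
Reactants: 6 chloroacetaldehyde dimethyl acetal
Product: 8 methoxyacetylene, via sodium methoxyacetylide 7 (not isolated)
Conditions: NaNH2, liq. NH3, −40 °C; cold aq. NH4Cl; distilled into cold toluene and used as a solution
Reagents that add atoms: none
Why: Twofold base-induced elimination (of HCl and of methanol) from the α-chloro acetal gives the sodium alkoxyacetylide, and protonation frees the volatile ynol ether, the classical preparation of 1-alkoxyalkynes.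

Step 5
Reactants: 5 methyl 2,4-bis(benzyloxy)-6-methyl-3-{(E)-[(4-methylbenzenesulfinyl)imino]methyl}benzoate, 8 methoxyacetylene
Product: 11 methyl 2,4-bis(benzyloxy)-3-{(1S)-3-methoxy-1-[(4-methylbenzenesulfinyl)amino]prop-2-yn-1-yl}-6-methylbenzoate, via lithium methoxyacetylide 9 (not isolated), via dimethyl(methoxyethynyl)aluminium 10 (not isolated)
Conditions: 8, n-BuLi, Et2O–toluene, −78 °C; Me2AlCl, −78 → 0 °C; then 5, toluene, −78 → −20 °C; aq. Rochelle salt
Reagents that add atoms: none
Why: 1,2-Addition of an alkynylalane to an N-sulfinyl aldimine, in which aluminium bridges the sulfinyl oxygen and the alkynyl group in a six-membered chair with p-tolyl equatorial, so with a sulfinyl group of the required handedness the alkyne is delivered to the Si face of the E-imine and the new carbon (the future C3) should form as (S); the minor diastereomer is removed by chromatography on base-washed silica.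

Step 6
Reactants: 11 methyl 2,4-bis(benzyloxy)-3-{(1S)-3-methoxy-1-[(4-methylbenzenesulfinyl)amino]prop-2-yn-1-yl}-6-methylbenzoate
Product: 12 methyl 2,4-bis(benzyloxy)-3-[(1S)-3-methoxy-1-(tosylamino)prop-2-yn-1-yl]-6-methylbenzoate
Conditions: mCPBA (1.05 equiv), solid NaHCO3, CH2Cl2, −40 → −20 °C
Reagents that add atoms: mCPBA OOC(=O)c1cccc(Cl)c1
Why: Peracid oxidation of a sulfinamide to the sulfonamide, in which the sulfur lone pair is a better nucleophile toward the peracid than the alkyne π-bond, and one equivalent at low temperature over bicarbonate keeps the carboxylic acid by-product away from the ynol ether; the carbon stereocentre is not involved.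

Step 7
Reactants: 12 methyl 2,4-bis(benzyloxy)-3-[(1S)-3-methoxy-1-(tosylamino)prop-2-yn-1-yl]-6-methylbenzoate, 13 propiolic acid
Product: 15 methyl 2,4-bis(benzyloxy)-3-[(1S)-3-methoxy-1-(N-tosylpropiolamido)prop-2-yn-1-yl]-6-methylbenzoate, via propioloyl chloride 14 (not isolated)
Conditions: 13, 1-chloro-N,N,2-trimethylprop-1-en-1-amine, CH2Cl2, 0 °C; separately 12, NaH, THF, 0 °C; acid chloride solution added at −78 → 0 °C
Reagents that add atoms: none
Why: N-Acylation of a sulfonamide anion with an acid chloride; making the acid chloride beforehand with the neutral α-chloroenamine means no free carboxylic acid or HCl meets the ynol ether, and the hard nitrogen anion should attack the acyl carbon and not the alkyne terminus at low temperature.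

Step 8
Reactants: 15 methyl 2,4-bis(benzyloxy)-3-[(1S)-3-methoxy-1-(N-tosylpropiolamido)prop-2-yn-1-yl]-6-methylbenzoate, 16 acetylene
Product: 17 methyl 2,4-bis(benzyloxy)-3-[(3S)-4-methoxy-1-oxo-2-tosylisoindolin-3-yl]-6-methylbenzoate
Conditions: RhCl(PPh3)3 (5 mol%), HC≡CH (1 atm), toluene, 40 °C; 15 added over 4 h
Reagents that add atoms: none
Why: Rh(I) binds the two tethered alkynes and couples them oxidatively to a rhodacyclopentadiene, which forms C3a–C7a and with it the five-membered lactam; acetylene then inserts and reductive elimination forms C4–C5 and C6–C7, closing the benzene ring. The closest known reaction type is the rhodium(I)-catalysed [2+2+2] cyclotrimerisation of N-sulfonyl- and amide-tethered 1,6-diynes with acetylene or monoalkynes to indolines and isoindolinones. The lactam closes by intramolecular alkyne–alkyne oxidative cyclisation across the three-atom C3–N2–C1 tether (a five-membered ring fused to the metallacycle), and the arene closes by intermolecular insertion of the third alkyne followed by C–C reductive elimination (a formal [4+2] on the metallacycle). No stereocentre is formed; C3 is a spectator sp3 carbon outside the reacting π-systems and should not epimerise under neutral conditions. The step needs cross- over homo-trimerisation and a single regiochemistry: the tether fixes the methoxy-bearing alkyne carbon as C4 and acetylene is symmetrical, the N-tosyl group populates the cisoid rotamer and pairs an electron-poor propiolimide-type alkyne with the electron-rich ynol ether for fast intramolecular coupling, and slow addition of 15 into acetylene-saturated solution suppresses diyne dimerisation. A neutral, chloride-bound catalyst in an aprotic solvent is chosen so that the ynol ether is not hydrated or ionised before it is consumed.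

Step 9
Reactants: 17 methyl 2,4-bis(benzyloxy)-3-[(3S)-4-methoxy-1-oxo-2-tosylisoindolin-3-yl]-6-methylbenzoate
Product: 18 methyl 2,4-bis(benzyloxy)-3-[(3S)-4-methoxy-1-oxoisoindolin-3-yl]-6-methylbenzoate
Conditions: SmI2 (3 equiv), THF, −78 °C; MeOH
Reagents that add atoms: none
Why: Single-electron reduction of the N-acyl sulfonamide by samarium(II) cleaves the weak N–S bond and expels sulfinate, a neutral low-temperature detosylation that should leave the ester, the benzyl ethers and the C3–H stereocentre untouched.

Step 10
Reactants: 18 methyl 2,4-bis(benzyloxy)-3-[(3S)-4-methoxy-1-oxoisoindolin-3-yl]-6-methylbenzoate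
Product: 19 methyl 2,4-dihydroxy-3-[(3S)-4-methoxy-1-oxoisoindolin-3-yl]-6-methylbenzoate
Conditions: H2 (1 atm), 10% Pd/C, EtOAc–MeOH, rt
Reagents that add atoms: none
Why: Palladium-catalysed hydrogenolysis of the two benzyl aryl ethers under neutral conditions avoids both acid (ionisation of the diarylmethyl C3–N bond) and base (deprotonation at C3); the lactam C–N bond should not be cleaved at 1 atm.

Step 11
Reactants: 19 methyl 2,4-dihydroxy-3-[(3S)-4-methoxy-1-oxoisoindolin-3-yl]-6-methylbenzoate, 20 prenyl bromide
Product: 22 methyl 6-hydroxy-5-[(3S)-4-methoxy-1-oxoisoindolin-3-yl]-2-methyl-3,3-bis(3-methylbut-2-en-1-yl)-4-oxocyclohexa-1,5-diene-1-carboxylate, via methyl 5-prenyl-2,4-dihydroxybenzoate 21 (not isolated)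
Conditions: 20 (2.6 equiv), KOH (3 equiv), H2O–MeOH, 0 °C → rt, argon
Reagents that add atoms: none
Why: Alkylative dearomatisation of a resorcinol dianion, as in the synthesis of hop β-acids: in a protic medium the phenoxide is alkylated at carbon, C5 of the benzoate being the only unsubstituted position ortho/para to the oxygens, and the second prenyl group should enter the same carbon because this keeps the ester-conjugated enolone (a stabilised vinylogous acid anion) intact while the carbon between the oxygens is shielded by the isoindolinone; cold aqueous hydroxide should not affect the C3 stereocentre.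

Step 12
Reactants: 22 methyl 6-hydroxy-5-[(3S)-4-methoxy-1-oxoisoindolin-3-yl]-2-methyl-3,3-bis(3-methylbut-2-en-1-yl)-4-oxocyclohexa-1,5-diene-1-carboxylate
Product: 24 (3S)-3-[2-hydroxy-4-methyl-5,5-bis(3-methylbut-2-en-1-yl)-6-oxocyclohexa-1,3-dien-1-yl]-4-methoxyisoindolin-1-one, via dienone carboxylic acid 23 (not isolated)
Conditions: LiI (5 equiv), pyridine, 100 °C, argon; aq. NaH2PO4
Reagents that add atoms: none
Why: Krapcho-type dealkoxycarbonylation, in which iodide removes the ester methyl group by SN2 attack (pyridine traps the methyl iodide) and the resulting vinylogous β-keto acid loses CO2 through its deconjugated tautomer in hot pyridine, as alkylidene β-dicarbonyl acids do in the Doebner reaction, leaving C–H at the former ester carbon.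

**Compound list**

1 | methyl orsellinate (methyl 2,4-dihydroxy-6-methylbenzoate) | COC(=O)c1c(C)cc(O)cc1O | starting material
2 | methyl 3-formyl-2,4-dihydroxy-6-methylbenzoate | COC(=O)c1c(C)cc(O)c(C=O)c1O | intermediate
3 | methyl 2,4-bis(benzyloxy)-3-formyl-6-methylbenzoate | COC(=O)c1c(C)cc(OCc2ccccc2)c(C=O)c1OCc1ccccc1 | intermediate
4 | 4-methylbenzenesulfinamide (one enantiomer; sulfur stereochemistry not shown in 4, 5 and 11) | Cc1ccc(cc1)S(=O)N | starting material
5 | methyl 2,4-bis(benzyloxy)-6-methyl-3-{(E)-[(4-methylbenzenesulfinyl)imino]methyl}benzoate | Cc1ccc(cc1)S(=O)/N=C/c1c(OCc2ccccc2)cc(C)c(C(=O)OC)c1OCc1ccccc1 | intermediate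
6 | chloroacetaldehyde dimethyl acetal | COC(CCl)OC | starting material
7 | sodium methoxyacetylide | COC#[C-].[Na+] | intermediate
8 | methoxyacetylene | COC#C | intermediate
9 | lithium methoxyacetylide | [Li]C#COC | intermediate
10 | dimethyl(methoxyethynyl)aluminium | C[Al](C)C#COC | intermediate
11 | methyl 2,4-bis(benzyloxy)-3-{(1S)-3-methoxy-1-[(4-methylbenzenesulfinyl)amino]prop-2-yn-1-yl}-6-methylbenzoate | COC#C[C@@H](c1c(OCc2ccccc2)cc(C)c(C(=O)OC)c1OCc1ccccc1)NS(=O)c1ccc(C)cc1 | intermediate
12 | methyl 2,4-bis(benzyloxy)-3-[(1S)-3-methoxy-1-(tosylamino)prop-2-yn-1-yl]-6-methylbenzoate | COC#C[C@@H](c1c(OCc2ccccc2)cc(C)c(C(=O)OC)c1OCc1ccccc1)NS(=O)(=O)c1ccc(C)cc1 | intermediate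
13 | propiolic acid | C#CC(=O)O | starting material
14 | propioloyl chloride | C#CC(=O)Cl | intermediate
15 | methyl 2,4-bis(benzyloxy)-3-[(1S)-3-methoxy-1-(N-tosylpropiolamido)prop-2-yn-1-yl]-6-methylbenzoate | COC#C[C@@H](c1c(OCc2ccccc2)cc(C)c(C(=O)OC)c1OCc1ccccc1)N(C(=O)C#C)S(=O)(=O)c1ccc(C)cc1 | intermediate
16 | acetylene | C#C | starting material
17 | methyl 2,4-bis(benzyloxy)-3-[(3S)-4-methoxy-1-oxo-2-tosylisoindolin-3-yl]-6-methylbenzoate | COc1cccc2c1[C@@H](c1c(OCc3ccccc3)cc(C)c(C(=O)OC)c1OCc1ccccc1)N(S(=O)(=O)c1ccc(C)cc1)C2=O | intermediate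
18 | methyl 2,4-bis(benzyloxy)-3-[(3S)-4-methoxy-1-oxoisoindolin-3-yl]-6-methylbenzoate | COc1cccc2c1[C@@H](c1c(OCc3ccccc3)cc(C)c(C(=O)OC)c1OCc1ccccc1)NC2=O | intermediate
19 | methyl 2,4-dihydroxy-3-[(3S)-4-methoxy-1-oxoisoindolin-3-yl]-6-methylbenzoate | COc1cccc2c1[C@@H](c1c(O)cc(C)c(C(=O)OC)c1O)NC2=O | intermediate
20 | prenyl bromide | CC(C)=CCBr | starting material
21 | methyl 2,4-dihydroxy-3-[(3S)-4-methoxy-1-oxoisoindolin-3-yl]-6-methyl-5-(3-methylbut-2-en-1-yl)benzoate | COc1cccc2c1[C@@H](c1c(O)c(CC=C(C)C)c(C)c(C(=O)OC)c1O)NC2=O | intermediate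
22 | methyl 6-hydroxy-5-[(3S)-4-methoxy-1-oxoisoindolin-3-yl]-2-methyl-3,3-bis(3-methylbut-2-en-1-yl)-4-oxocyclohexa-1,5-diene-1-carboxylate | COc1cccc2c1[C@@H](C1=C(O)C(C(=O)OC)=C(C)C(CC=C(C)C)(CC=C(C)C)C1=O)NC2=O | intermediate
23 | 6-hydroxy-5-[(3S)-4-methoxy-1-oxoisoindolin-3-yl]-2-methyl-3,3-bis(3-methylbut-2-en-1-yl)-4-oxocyclohexa-1,5-diene-1-carboxylic acid | COc1cccc2c1[C@@H](C1=C(O)C(C(=O)O)=C(C)C(CC=C(C)C)(CC=C(C)C)C1=O)NC2=O | intermediate
24 | (3S)-3-[2-hydroxy-4-methyl-5,5-bis(3-methylbut-2-en-1-yl)-6-oxocyclohexa-1,3-dien-1-yl]-4-methoxyisoindolin-1-one (CNP0508988.1) | COc1cccc2c1[C@@H](C1=C(O)C=C(C)C(CC=C(C)C)(CC=C(C)C)C1=O)NC2=O | target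

**Totals.** Total step count: 12. Longest linear sequence: 11 steps (1, 2, 3, 5, 6, 7, 8, 9, 10, 11, 12, from methyl orsellinate); step 4 is a one-step side branch.

**Steps most likely to fail**

1. Step 8. Homo-trimerisation of acetylene or dimerisation of the diyne may outrun the cross-reaction, or the ynol ether may be hydrated or ionised at the metal before it is incorporated. Fallback (no cyclotrimerisation; the isoindolinone is assembled by directed ortho-metalation): setting out from the (R) form of sulfinimine 5 (F4, made by the step 3 condensation, here with (R)-4-methylbenzenesulfinamide), N,N-diethyl-3-methoxybenzamide is lithiated between its two directing groups (s-BuLi, TMEDA, THF, −78 °C), transmetalated with MgBr2·OEt2 and added in toluene through a magnesium–sulfinyl-oxygen chelate (chair), which should give N,N-diethyl-2-[(S)-[2,6-bis(benzyloxy)-3-(methoxycarbonyl)-4-methylphenyl]{[(R)-4-methylbenzenesulfinyl]amino}methyl]-3-methoxybenzamide F1. HCl in methanol (no ynol ether exists on this path) removes the sulfinyl group to give N,N-diethyl-2-[(S)-amino[2,6-bis(benzyloxy)-3-(methoxycarbonyl)-4-methylphenyl]methyl]-3-methoxybenzamide F2, which should close to the lactam with loss of diethylamine on heating in toluene with catalytic acetic acid, coming back to the route at 18.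

2. Step 11. Alkylation may go to oxygen instead of carbon, stop after the first prenylation, or take place at the ester-bearing carbon. Fallback (palladium π-allyl chemistry in place of SN2 alkylation): setting out from 19, tert-butyl prenyl carbonate and catalytic Pd(PPh3)4 in THF (Tsuji–Trost prenylation) should deliver the prenyl unit to carbon, and O-prenyl ethers formed on the way are re-ionised by palladium and funnelled to the C-alkylated products; the sequence passes through 21 and comes back to the route at 22. It makes no new compound.

3. Step 6. The electron-rich alkyne may be oxidised alongside sulfur, or the carboxylic acid by-product may add to the ynol ether. Fallback (sulfur is brought in already as sulfonyl, so no oxidation is needed): setting out from aldehyde 3, condensation with p-toluenesulfonamide (Ti(OEt)4, THF, 60 °C) should give methyl 2,4-bis(benzyloxy)-6-methyl-3-[(E)-(tosylimino)methyl]benzoate F3. A zinc-mediated enantioselective alkynylation with methoxyacetylene 8 (Me2Zn, 3,3'-dibromo-BINOL ligand, toluene) should then give the sulfonamide directly, coming back to the route at 12; the ligand antipode is chosen for the (S) product and the enantiomeric purity is raised by crystallisation.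

**Further compounds**

F1 | step 8 | N,N-diethyl-2-[(S)-[2,6-bis(benzyloxy)-3-(methoxycarbonyl)-4-methylphenyl]{[(R)-4-methylbenzenesulfinyl]amino}methyl]-3-methoxybenzamide | CCN(CC)C(=O)c1cccc(OC)c1[C@@H](c1c(OCc2ccccc2)cc(C)c(C(=O)OC)c1OCc1ccccc1)N[S@](=O)c1ccc(C)cc1
F2 | step 8 | N,N-diethyl-2-[(S)-amino[2,6-bis(benzyloxy)-3-(methoxycarbonyl)-4-methylphenyl]methyl]-3-methoxybenzamide | CCN(CC)C(=O)c1cccc(OC)c1[C@@H](c1c(OCc2ccccc2)cc(C)c(C(=O)OC)c1OCc1ccccc1)N
F3 | step 6 | methyl 2,4-bis(benzyloxy)-6-methyl-3-[(E)-(tosylimino)methyl]benzoate | Cc1ccc(cc1)S(=O)(=O)/N=C/c1c(OCc2ccccc2)cc(C)c(C(=O)OC)c1OCc1ccccc1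
F4 | step 8 | methyl 2,4-bis(benzyloxy)-6-methyl-3-[(E)-{[(R)-4-methylbenzenesulfinyl]imino}methyl]benzoate | Cc1ccc(cc1)[S@@](=O)/N=C/c1c(OCc2ccccc2)cc(C)c(C(=O)OC)c1OCc1ccccc1
F0 | step 11 | none | none
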